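**Retrosynthetic overview**
1. Target 18 is traced back, through desilylation, hydrogenolysis of a C4'–Br bond and O-monomethylation, to the bromo diol 15.
2. Key disconnection: the aryl–CH2 bonds at C2' and C6' of ring B. Each of these carbons is ortho to a ring B oxygen (on C3' and on C5') and flanks C1', which carries the benzofuran-2-yl group; C4' lies between the two oxygens. Both prenyl groups are therefore delivered from oxygen by a twofold [3,3] shift of the bis(1,1-dimethylallyl) ether 13, with C4' blocked by bromine.
3. 13 comes from bromoresorcinol 11 by copper-catalysed O-(1,1-dimethylpropargyl)ation and alkyne semihydrogenation.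
4. 11 comes from closure of the furan ring (C2=C3 bond, intramolecular Wittig) between phosphonium salt 4 (ring A, from 2,4-dihydroxybenzaldehyde 1) and acid chloride 7 (ring B, from 4-bromo-3,5-dihydroxybenzoic acid 5).
5. Ring order: rings A and B are bought as benzene rings; the furan ring is the only ring formed (step 6); the key step closes no ring.

Key step: step 10

Remark: ring B is numbered C1'–C6' with C1' bonded to C2 of the benzofuran. The benzofuran 6-oxygen is carried as a triisopropylsilyl (not tert-butyldimethylsilyl) ether, because it has to pass pyrrolidine, DBU in MeCN and K2CO3/MeI, which can cleave less hindered aryl silyl ethers. The two phenols of 15 are taken as equivalent through rotation about the C1'–C2 bond.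

**Route**

Step 1
Reactants: 1 2,4-dihydroxybenzaldehyde
Product: 2 2-hydroxy-4-(triisopropylsilyloxy)benzaldehyde
Conditions: TIPSCl (1.05 equiv), imidazole, CH2Cl2, 0 °C to rt
Reagents that add atoms: triisopropylsilyl chloride, CC(C)[Si](Cl)(C(C)C)C(C)C
Why: Selective O-silylation should occur at the 4-OH because the 2-OH is tied up in a hydrogen bond to the aldehyde and is the less nucleophilic phenol.

Step 2
Reactants: 2 2-hydroxy-4-(triisopropylsilyloxy)benzaldehyde
Product: 3 2-(hydroxymethyl)-5-(triisopropylsilyloxy)phenol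
Conditions: NaBH4, THF/MeOH, 0 °C; aq. NH4Cl work-up
Reagents that add atoms: none
Why: Borohydride reduction of an aryl aldehyde is fast at 0 °C and should leave the hindered aryl silyl ether intact; the acid-sensitive benzylic alcohol is used directly.

Step 3
Reactants: 3 2-(hydroxymethyl)-5-(triisopropylsilyloxy)phenol
Product: 4 [2-hydroxy-4-(triisopropylsilyloxy)benzyl]triphenylphosphonium bromide
Conditions: PPh3·HBr, MeCN, 70 °C
Reagents that add atoms: triphenylphosphine hydrobromide, [Br-].c1ccc([PH+](c2ccccc2)c2ccccc2)cc1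
Why: The electron-rich ortho-hydroxybenzyl alcohol ionises under the mild acid to an ortho-quinone methide-type cation that is captured by PPh3, the standard preparation of 2-hydroxybenzylphosphonium salts.

Step 4
Reactants: 5 4-bromo-3,5-dihydroxybenzoic acid
Product: 6 3,5-diacetoxy-4-bromobenzoic acid
Conditions: Ac2O, pyridine, DMAP (cat.), rt; then H2O
Reagents that add atoms: acetic anhydride, CC(=O)OC(C)=O
Why: DMAP-catalysed O-acetylation caps both phenols, and the mixed anhydride formed at the carboxyl group is hydrolysed on aqueous work-up.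

Step 5
Reactants: 6 3,5-diacetoxy-4-bromobenzoic acid
Product: 7 3,5-diacetoxy-4-bromobenzoyl chloride
Conditions: (COCl)2, DMF (cat.), CH2Cl2, 0 °C to rt; evaporate
Reagents that add atoms: oxalyl chloride, O=C(Cl)C(Cl)=O
Why: Vilsmeier-type activation converts the acid into the acid chloride under conditions that aryl acetates and the aryl bromide tolerate.

Step 6
Reactants: 4 [2-hydroxy-4-(triisopropylsilyloxy)benzyl]triphenylphosphonium bromide; 7 3,5-diacetoxy-4-bromobenzoyl chloride
Product: 10 2-bromo-5-[6-(triisopropylsilyloxy)-1-benzofuran-2-yl]-1,3-phenylene diacetate, via O-aroyl phosphonium bromide 8 (not isolated), via phosphorus ylide 9 (not isolated)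
Conditions: Et3N (3.5 equiv), toluene, rt then 110 °C
Reagents that add atoms: none
Why: O-acylation of the phenol, deprotonation to the benzylic ylide and intramolecular Wittig olefination of the aryl ester carbonyl close the furan ring (5-exo attack on the ester, then loss of Ph3PO), a standard route to 2-arylbenzofurans.

Step 7
Reactants: 10 2-bromo-5-[6-(triisopropylsilyloxy)-1-benzofuran-2-yl]-1,3-phenylene diacetate
Product: 11 2-bromo-5-[6-(triisopropylsilyloxy)-1-benzofuran-2-yl]benzene-1,3-diol
Conditions: pyrrolidine (4 equiv), THF, 0 °C to rt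
Reagents that add atoms: none
Why: Aminolysis of aryl acetates by a secondary amine is fast (the ortho-bromophenoxide is a good leaving group), while the amine has no affinity for silicon, so the triisopropylsilyl ether should survive.

Step 8
Reactants: 11 2-bromo-5-[6-(triisopropylsilyloxy)-1-benzofuran-2-yl]benzene-1,3-diol
Product: 12 2-[4-bromo-3,5-bis(2-methylbut-3-yn-2-yloxy)phenyl]-6-(triisopropylsilyloxy)-1-benzofuran
Conditions: 3-chloro-3-methylbut-1-yne (3 equiv), DBU (3.2 equiv), CuCl2·2H2O (1 mol %), dry MeCN, 0 °C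
Reagents that add atoms: 3-chloro-3-methylbut-1-yne, C#CC(C)(C)Cl
Why: Copper-catalysed propargylic substitution (copper acetylide, then a copper allenylidene-type electrophile) lets the acidic ortho-bromophenoxides attack the tertiary carbon, the established way to make hindered aryl 1,1-dimethylpropargyl ethers that direct substitution cannot give.

Step 9
Reactants: 12 2-[4-bromo-3,5-bis(2-methylbut-3-yn-2-yloxy)phenyl]-6-(triisopropylsilyloxy)-1-benzofuran
Product: 13 2-[4-bromo-3,5-bis(2-methylbut-3-en-2-yloxy)phenyl]-6-(triisopropylsilyloxy)-1-benzofuran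
Conditions: H2 (1 atm), Pd/CaCO3 poisoned with Pb(OAc)2 (Lindlar catalyst), quinoline, EtOAc, rt, stopped after 2 equiv H2
Reagents that add atoms: none
Why: Lindlar semihydrogenation reduces the terminal alkynes to vinyl groups, and the poisoned catalyst should spare the aryl bromide, the benzofuran C2=C3 bond and the new alkenes.

Step 10
Reactants: 13 2-[4-bromo-3,5-bis(2-methylbut-3-en-2-yloxy)phenyl]-6-(triisopropylsilyloxy)-1-benzofuran
Product: 15 2-bromo-4,6-bis(3-methylbut-2-en-1-yl)-5-[6-(triisopropylsilyloxy)-1-benzofuran-2-yl]benzene-1,3-diol, via mono-rearranged phenol 14 (not isolated)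
Conditions: PhNEt2 (degassed), 150 °C, Ar
Reagents that add atoms: none
Why: Each tertiary allyl aryl ether undergoes a concerted [3,3] sigmatropic shift through a chair-like six-membered transition state in which the O–CMe2 bond breaks while the terminal CH2 bonds to the ortho carbon C2' (then C6'), and tautomerisation of the resulting cyclohexadienone to the phenol makes each shift irreversible, the mono-rearranged phenol 14 reacting on in the same flask. This is the aromatic ortho-Claisen rearrangement of 1,1-dimethylallyl aryl ethers, whose allylic inversion turns the ether carbon into the alkene terminus and so gives linear prenyl groups. No ring is closed and no stereocentre is formed. The step needs site selectivity for C2' and C6' over C4', and the bromine at C4' secures it, because a shift to that carbon gives a dienone that cannot enolise and returns by retro-Claisen, so material funnels to the two CH sites next to C1'. Delivery from the oxygens on C3' and C5' is intramolecular and therefore tolerates the crowding by the benzofuran-2-yl group, and the basic amine solvent keeps the medium non-acidic so that ionisation of the tertiary ethers to isoprene and closure of the ortho-prenylphenols to chromans are held back.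

Step 11
Reactants: 15 2-bromo-4,6-bis(3-methylbut-2-en-1-yl)-5-[6-(triisopropylsilyloxy)-1-benzofuran-2-yl]benzene-1,3-diol
Product: 16 2-bromo-3-methoxy-4,6-bis(3-methylbut-2-en-1-yl)-5-[6-(triisopropylsilyloxy)-1-benzofuran-2-yl]phenol
Conditions: MeI (1.0 equiv), K2CO3 (1.0 equiv), acetone, rt; recovered 15 resubmitted
Reagents that add atoms: iodomethane, CI
Why: Williamson O-methylation with one equivalent each of base and MeI should give the monomethyl ether as the main component of a statistical mixture, the ortho-bromine making the phenols acidic enough for carbonate at room temperature where the silyl ether is safe.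

Step 12
Reactants: 16 2-bromo-3-methoxy-4,6-bis(3-methylbut-2-en-1-yl)-5-[6-(triisopropylsilyloxy)-1-benzofuran-2-yl]phenol
Product: 17 5-methoxy-2,4-bis(3-methylbut-2-en-1-yl)-3-[6-(triisopropylsilyloxy)-1-benzofuran-2-yl]phenol
Conditions: Pd(OAc)2 (10 mol %), PPh3 (40 mol %), HCO2H, Et3N, DMF, 80 °C
Reagents that add atoms: none
Why: Palladium-catalysed transfer hydrogenolysis (oxidative addition of zerovalent palladium into C–Br, formate exchange, decarboxylation to the aryl palladium hydride, reductive elimination) replaces bromine by hydrogen without reducing the trisubstituted prenyl alkenes or the benzofuran.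

Step 13
Reactants: 17 5-methoxy-2,4-bis(3-methylbut-2-en-1-yl)-3-[6-(triisopropylsilyloxy)-1-benzofuran-2-yl]phenol
Product: 18 2-[3-hydroxy-5-methoxy-2,6-bis(3-methylbut-2-en-1-yl)phenyl]-1-benzofuran-6-ol (target)
Conditions: TBAF (1.1 equiv), AcOH (1.1 equiv), THF, 0 °C
Reagents that add atoms: none
Why: Fluoride cleaves the aryl O–Si bond, and the acetic acid buffer keeps the medium near neutral so that the ortho-prenylphenol units neither cyclise nor oxidise.

**Compound list**
1 | 2,4-dihydroxybenzaldehyde | O=Cc1ccc(O)cc1O | starting material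
2 | 2-hydroxy-4-(triisopropylsilyloxy)benzaldehyde | O=Cc1ccc(O[Si](C(C)C)(C(C)C)C(C)C)cc1O | intermediate
3 | 2-(hydroxymethyl)-5-(triisopropylsilyloxy)phenol | OCc1ccc(O[Si](C(C)C)(C(C)C)C(C)C)cc1O | intermediate
4 | [2-hydroxy-4-(triisopropylsilyloxy)benzyl]triphenylphosphonium bromide | Oc1cc(O[Si](C(C)C)(C(C)C)C(C)C)ccc1C[P+](c1ccccc1)(c1ccccc1)c1ccccc1.[Br-] | intermediate
5 | 4-bromo-3,5-dihydroxybenzoic acid | O=C(O)c1cc(O)c(Br)c(O)c1 | starting material
6 | 3,5-diacetoxy-4-bromobenzoic acid | CC(=O)Oc1cc(C(=O)O)cc(OC(C)=O)c1Br | intermediate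
7 | 3,5-diacetoxy-4-bromobenzoyl chloride | CC(=O)Oc1cc(C(Cl)=O)cc(OC(C)=O)c1Br | intermediate
8 | [2-(3,5-diacetoxy-4-bromobenzoyloxy)-4-(triisopropylsilyloxy)benzyl]triphenylphosphonium bromide | CC(=O)Oc1cc(C(=O)Oc2cc(O[Si](C(C)C)(C(C)C)C(C)C)ccc2C[P+](c2ccccc2)(c2ccccc2)c2ccccc2)cc(OC(C)=O)c1Br.[Br-] | intermediate
9 | 2-[(triphenylphosphoranylidene)methyl]-5-(triisopropylsilyloxy)phenyl 3,5-diacetoxy-4-bromobenzoate (ylide of 8) | CC(=O)Oc1cc(C(=O)Oc2cc(O[Si](C(C)C)(C(C)C)C(C)C)ccc2C=P(c2ccccc2)(c2ccccc2)c2ccccc2)cc(OC(C)=O)c1Br | intermediate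
10 | 2-bromo-5-[6-(triisopropylsilyloxy)-1-benzofuran-2-yl]-1,3-phenylene diacetate | CC(=O)Oc1cc(-c2cc3ccc(O[Si](C(C)C)(C(C)C)C(C)C)cc3o2)cc(OC(C)=O)c1Br | intermediate
11 | 2-bromo-5-[6-(triisopropylsilyloxy)-1-benzofuran-2-yl]benzene-1,3-diol | Oc1cc(-c2cc3ccc(O[Si](C(C)C)(C(C)C)C(C)C)cc3o2)cc(O)c1Br | intermediate
12 | 2-[4-bromo-3,5-bis(2-methylbut-3-yn-2-yloxy)phenyl]-6-(triisopropylsilyloxy)-1-benzofuran | C#CC(C)(C)Oc1cc(-c2cc3ccc(O[Si](C(C)C)(C(C)C)C(C)C)cc3o2)cc(OC(C)(C)C#C)c1Br | intermediate
13 | 2-[4-bromo-3,5-bis(2-methylbut-3-en-2-yloxy)phenyl]-6-(triisopropylsilyloxy)-1-benzofuran | C=CC(C)(C)Oc1cc(-c2cc3ccc(O[Si](C(C)C)(C(C)C)C(C)C)cc3o2)cc(OC(C)(C)C=C)c1Br | intermediate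
14 | 2-bromo-3-(2-methylbut-3-en-2-yloxy)-6-(3-methylbut-2-en-1-yl)-5-[6-(triisopropylsilyloxy)-1-benzofuran-2-yl]phenol | C=CC(C)(C)Oc1cc(-c2cc3ccc(O[Si](C(C)C)(C(C)C)C(C)C)cc3o2)c(CC=C(C)C)c(O)c1Br | intermediate
15 | 2-bromo-4,6-bis(3-methylbut-2-en-1-yl)-5-[6-(triisopropylsilyloxy)-1-benzofuran-2-yl]benzene-1,3-diol | Oc1c(Br)c(O)c(CC=C(C)C)c(-c2cc3ccc(O[Si](C(C)C)(C(C)C)C(C)C)cc3o2)c1CC=C(C)C | intermediate
16 | 2-bromo-3-methoxy-4,6-bis(3-methylbut-2-en-1-yl)-5-[6-(triisopropylsilyloxy)-1-benzofuran-2-yl]phenol | COc1c(Br)c(O)c(CC=C(C)C)c(-c2cc3ccc(O[Si](C(C)C)(C(C)C)C(C)C)cc3o2)c1CC=C(C)C | intermediate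
17 | 5-methoxy-2,4-bis(3-methylbut-2-en-1-yl)-3-[6-(triisopropylsilyloxy)-1-benzofuran-2-yl]phenol | COc1cc(O)c(CC=C(C)C)c(-c2cc3ccc(O[Si](C(C)C)(C(C)C)C(C)C)cc3o2)c1CC=C(C)C | intermediate
18 | 2-[3-hydroxy-5-methoxy-2,6-bis(3-methylbut-2-en-1-yl)phenyl]-1-benzofuran-6-ol | COc1cc(O)c(CC=C(C)C)c(-c2cc3ccc(O)cc3o2)c1CC=C(C)C | target

**Step count**
Total: 13 steps. Longest linear sequence: 11 steps (steps 1, 2, 3, 6, 7, 8, 9, 10, 11, 12, 13 from 1); the branch from 5 contributes steps 4 and 5.

**Steps most likely to fail**

Step 10 (double Claisen rearrangement). Three processes could compete: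
- heterolysis of the tertiary allylic C–O bonds with loss of isoprene, which would return phenols without C–C bond formation;
- a shift to the brominated C4' followed by Cope transfer to the para carbon, which would place a reversed 1,1-dimethylallyl group at C6', or loss of bromine from that dienone;
- closure of the new ortho-prenylphenols to chromans.

The fallback sets out from 11. O-Allylation with allyl bromide and K2CO3 in acetone should give the bis(allyl) ether 2-[3,5-bis(allyloxy)-4-bromophenyl]-6-(triisopropylsilyloxy)-1-benzofuran F1. Heating F1 in PhNEt2 at about 190 °C should bring about the double Claisen rearrangement to 4,6-diallyl-2-bromo-5-[6-(triisopropylsilyloxy)-1-benzofuran-2-yl]benzene-1,3-diol F2. A primary allyl ether does not ionise, and an unsubstituted allyl group reaches C2' and C6' unchanged whether it travels by the direct ortho shift or by the detour through C4'. Cross-metathesis of both terminal alkenes with excess 2-methylbut-2-ene and the second-generation Grubbs catalyst RuCl2(=CHPh)(PCy3)(H2IMes) in CH2Cl2 at 40 °C would then install the dimethyl-substituted alkene termini. The fallback comes back to the route at 15.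

Step 11 (monomethylation). The second phenol is methylated at a rate close to that of the first, so over-alkylation and incomplete conversion would leave diol, monomethyl and dimethyl ether side by side, and their separation may be laborious.

The fallback sets out from 15 and comes back to the route at the target 18:
- Exhaustive methylation (excess MeI, K2CO3, acetone, reflux) should give the dimethyl ether 2-[4-bromo-3,5-dimethoxy-2,6-bis(3-methylbut-2-en-1-yl)phenyl]-6-(triisopropylsilyloxy)-1-benzofuran F3. Over-methylated material from step 11 can be added here.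
- Hydrogenolysis of the C–Br bond under the conditions of step 12 would give 2-[3,5-dimethoxy-2,6-bis(3-methylbut-2-en-1-yl)phenyl]-6-(triisopropylsilyloxy)-1-benzofuran F4.
- Desilylation with TBAF/AcOH in THF would give 2-[3,5-dimethoxy-2,6-bis(3-methylbut-2-en-1-yl)phenyl]-1-benzofuran-6-ol F5.
- Treatment of F5 with excess NaSEt in degassed DMF at 120 °C, then acidification, should remove one methyl group only, by SN2 attack of thiolate at the methyl carbon. The aryloxide formed by the first demethylation makes ring B too electron-rich to release a second one.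

Step 12 (removal of bromine). Oxidative addition into the electron-rich C–Br bond flanked by two oxygen substituents may be slow, and a long-lived palladium hydride could shift the prenyl double bonds.

The fallback sets out from 16. Treatment with t-BuLi (3.3 equiv) in THF at −78 °C should deprotonate the phenol and exchange bromine for lithium, giving lithium 2-lithio-3-methoxy-4,6-bis(3-methylbut-2-en-1-yl)-5-[6-(triisopropylsilyloxy)-1-benzofuran-2-yl]phenolate F6. Quenching with MeOH at −78 °C would protonate C4' and the phenoxide. The fallback comes back to the route at 17.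

**Further compounds**
F1 | step 10 | 2-[3,5-bis(allyloxy)-4-bromophenyl]-6-(triisopropylsilyloxy)-1-benzofuran | C=CCOc1cc(-c2cc3ccc(O[Si](C(C)C)(C(C)C)C(C)C)cc3o2)cc(OCC=C)c1Br
F2 | step 10 | 4,6-diallyl-2-bromo-5-[6-(triisopropylsilyloxy)-1-benzofuran-2-yl]benzene-1,3-diol | Oc1c(Br)c(O)c(CC=C)c(-c2cc3ccc(O[Si](C(C)C)(C(C)C)C(C)C)cc3o2)c1CC=C
F3 | step 11 | 2-[4-bromo-3,5-dimethoxy-2,6-bis(3-methylbut-2-en-1-yl)phenyl]-6-(triisopropylsilyloxy)-1-benzofuran | COc1c(Br)c(OC)c(CC=C(C)C)c(-c2cc3ccc(O[Si](C(C)C)(C(C)C)C(C)C)cc3o2)c1CC=C(C)C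
F4 | step 11 | 2-[3,5-dimethoxy-2,6-bis(3-methylbut-2-en-1-yl)phenyl]-6-(triisopropylsilyloxy)-1-benzofuran | COc1cc(OC)c(CC=C(C)C)c(-c2cc3ccc(O[Si](C(C)C)(C(C)C)C(C)C)cc3o2)c1CC=C(C)C
F5 | step 11 | 2-[3,5-dimethoxy-2,6-bis(3-methylbut-2-en-1-yl)phenyl]-1-benzofuran-6-ol | COc1cc(OC)c(CC=C(C)C)c(-c2cc3ccc(O)cc3o2)c1CC=C(C)C
F6 | step 12 | lithium 2-lithio-3-methoxy-4,6-bis(3-methylbut-2-en-1-yl)-5-[6-(triisopropylsilyloxy)-1-benzofuran-2-yl]phenolate | [Li]Oc1c([Li])c(OC)c(CC=C(C)C)c(-c2cc3ccc(O[Si](C(C)C)(C(C)C)C(C)C)cc3o2)c1CC=C(C)C
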